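## The problem

The target is an unsymmetrical biflavonoid. A 5-hydroxy-7-methoxyflavone carries at C-4' of its ring B an ether oxygen that is bonded to C-6 of a (2S)-5,4'-dihydroxy-7-methoxyflavanone. On the flavanone side this oxygen sits between the 5-hydroxyl and the 7-methoxy group, so the diaryl ether is di-ortho-substituted and is best made early, on a small symmetric ring. The only stereocentre is C-2 of the flavanone; no second centre can relay to it, so a chiral catalyst must set it. That centre is fragile: base opens ring C by a retro-oxa-Michael reaction to the achiral chalcone, and a free 4'-phenoxide opens it through a quinone methide. The two halves share the same ring A pattern and differ only in oxidation level at C-2/C-3, so no late dehydrogenation or reduction can tell them apart, and the flavone has to be formed at its own oxidation level. Three phenols (two of them chelated to carbonyl groups) and two methyl ethers that must stay rule out strong Lewis acid, strong base and oxidants late in the route. The enabling feature is the flavone pyranone (O-1, C-2, C-3, C-4, C-4a): C-4 is a lone carbonyl carbon that carbon monoxide can supply, C-3 and C-2 with their aryl group map onto a terminal arylacetylene, and C-4a has oxygen on both neighbours (C-5 and C-8a) with the methoxy group para, so the aryl iodide precursor is symmetric and either oxygen can close the ring.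

## Retrosynthesis

**Silyl ether.** Target 26 is taken back to its 4'-O-triisopropylsilyl ether 25. No skeletal bond is cut. The silyl group is there because the step before it runs in a secondary amine, where a free 4'-phenoxide would invite ring opening at C-2. The forward reaction only has to remove an aryl silyl ether with buffered fluoride.

**Flavone pyranone (key disconnection).** In 25 three bonds are cut at once: C-4a–C-4, C-4–C-3 and O-1–C-2 of the flavone. This gives the symmetric diacetate 6, carbon monoxide 22 and the terminal alkyne 21, which already holds the complete flavanone and the diaryl ether.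
- Neighbouring cuts are weaker here. An acyl-transfer route through a 1,3-diketone needs strong base and then acid. Oxidative cyclisation of a chalcone would also dehydrogenate the flavanone. A cut at C-2–C-1' would require a separately made 5-hydroxychromone electrophile.
- The diacetate 6 is preferred to the free diol 5. It is neutral and less electron-rich for the insertion of palladium, it keeps the phenoxide masked until the carbon–carbon bonds exist, and iodophenol acetates are the substrates for which this annulation runs at 40 °C under one atmosphere of 22.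
- The forward reaction must close 6-endo (no aurone) and must leave C-2 of the flavanone untouched.

**Alkyne.** Alkyne 21 is cut at the C(sp)–C(aryl) bond, through the C-silyl alkyne 20, to aryl iodide 18 and ethynyltrimethylsilane 19. The triple bond is introduced last on this fragment because it would not survive the arylrhodium, boron Lewis acid or peracid steps that come earlier. The iodine is carried from the first step of the arm as a placeholder. The forward steps must be mild and, for the desilylation, non-basic.

**Protecting-group adjustment.** Silyl ether 18 comes from diol 17 by selective silylation of the non-chelated 4'-hydroxyl. Diol 17 comes from the 5,7-dimethyl 4'-benzyl ether 16 by one treatment with a chelating boron Lewis acid. The two methoxy groups of 16 derive from a symmetric precursor and differ only because one is peri to the carbonyl; that difference is what the forward cleavage uses.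

**Stereocentre.** Flavanone 16 is cut at C-2–C-1' to the flat chromone 14 and 4-(benzyloxy)phenylboronic acid 15. This is preferred to closing O-1–C-2 by displacement at a carbinol: a para-oxygenated benzylic carbinol ionises easily, and the sequence would be several steps longer. It is also preferred to cyclising a chalcone, where enantiocontrol is poor. The forward reaction is a catalyst-controlled aryl transfer to the Re face of C-2.

**Chromone.** Chromone 14 loses C-2 (a one-carbon amide acetal) to give acetophenone 12. Cutting C-4a–C-4 of 12 gives phenol 11, whose two free ortho positions are equivalent, so the acylation has no regiochemical question.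

**Diaryl ether.** Phenol 11 is the Dakin product of aldehyde 9. Cutting the ether C–O bond of 9 gives syringaldehyde 7 and 4-iodophenylboronic acid 8. Making the hindered ether first, on a cheap symmetric phenol and at room temperature, is preferred to any later coupling at a hexasubstituted ring. Nucleophilic aromatic substitution is not available because the iodophenyl ring has no activating group.

**Iodoresorcinol.** Diacetate 6 comes from diol 5 and this from the bis(methoxymethyl) ether 4. The C–I bond of 4 is cut through aryllithium 3 back to 2 and 5-methoxyresorcinol 1. Metalation between the two acetal oxygens fixes the symmetric isomer, which direct iodination of 1 might not do.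

## Roads not taken

Alternative 1: The cut removes two C–C bonds of flavone ring B (C-2'–C-3' and C-4'–C-5'). In the forward step the aryl ynol ether A1 adds across C-3 and C-6 of methyl coumalate A2 and the adduct loses CO2 to give the para-aryloxybenzoate A3.
- Merits: it is metal-free and its regiochemistry is set by polarisation. The hindered C–O bond is made on an sp carbon before the ring exists, which is better than the copper-mediated arylation of a di-ortho-substituted phenol in step 5 of the chosen plan.
- Weak points: the ring it builds is a plain para-disubstituted benzene that can be bought. A1 needs several steps from 7 and is sensitive. After A3 both heterocycles and the stereocentre are still to be made, the flavone by an acyl-transfer and cyclodehydration sequence under strong base and acid.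
- Comparison: the chosen plan makes the same ether in one step, with an iodonium fallback for the hindered coupling, and spends its key step on the pyranone, which is worth far more.

Alternative 2: The cut removes C-5–C-4a and C-8a–C-8 of flavanone ring A. Heating cyclobutenone A4 with the chiral siloxyalkyne A5 gives the pentasubstituted phenol A6 by a Danheiser benzannulation (ketene formation, [2+2] addition, ring opening and 6π closure).
- Merits: every substituent of ring A is placed and differentiated by the mechanism (free 5-OH, silylated 8a-oxygen). This is better than the chelation-controlled demethylation in step 10 of the chosen plan. The stereocentre arrives with A5, so no catalytic asymmetric step is needed on advanced material.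
- Weak points: A4 and A5 are both multi-step and labile, and the ring pattern they build is already present in 7. After A6 the pyran must be closed with inversion at a para-oxygenated benzylic carbinol (ionisation risk), C-4 must be oxidised from CH2 to the ketone beside an electron-rich ring and a flavone, and the flavone 5-methyl ether must be cleaved.
- Comparison: the chosen plan is shorter and its ring A chemistry is standard. What it has to set against the clean oxygen differentiation of A6 is the symmetry of its intermediates and a fallback that moves the demethylation to the achiral chromone.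

Alternative 3: The cut removes C-3–C-4 and O-1–C-2 of flavanone ring C. Salicylaldehyde A7, an orthoester and a chiral confined Brønsted acid give a methoxy-substituted ortho-quinone methide that adds styrene A8 to form the cis-4-methoxyflavan A9.
- Merits: it is the most convergent road, and the stereocentre is created in the ring-forming step itself. No base-labile flavanone is carried through amine-containing steps. Here it is better than the chosen plan, which takes C-2 through four such steps.
- Weak points: A9 is one oxidation level below the flavanone, so C-4 must be converted into the ketone and three ethers then cleaved. The acid catalyst has to ionise an aldehyde flanked by methoxy and aryloxy groups while the basic flavone carbonyl competes for it. A8 is prone to cationic oligomerisation. The demonstrated scope is far from a hexasubstituted salicylaldehyde that carries a flavone.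
- Comparison: the chosen plan offsets its exposure of C-2 with low temperature, a blocked 4'-oxygen and a key step whose reaction type is established on closely related iodophenol acetates.

Key step: step 14

## Route

Assumption: the (S)-configured biaryl bisphosphine in step 9 is assigned to the 2S product by analogy with the facial sense of rhodium-catalysed arylation of cyclic enones; if the first run shows the opposite sense, the (R)-ligand is used and nothing else changes.

Step 1
Reactants: 1 5-methoxybenzene-1,3-diol (5-methoxyresorcinol)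
Product: 2 1-methoxy-3,5-bis(methoxymethoxy)benzene
Conditions: MOMCl (2.5 equiv), iPr2NEt (3 equiv), CH2Cl2, 0 °C → rt
Reagents that add atoms: chloromethyl methyl ether (MOMCl), COCCl
Why: O-Alkylation of both phenols with a reactive α-chloro ether (acetal protection); the methoxymethyl groups are chosen because they direct the lithiation of step 2 and leave under mild acid.

Step 2
Reactants: 2 1-methoxy-3,5-bis(methoxymethoxy)benzene
Product: 4 2-iodo-5-methoxy-1,3-bis(methoxymethoxy)benzene, via C-2 aryllithium 3 (not isolated)
Conditions: n-BuLi (1.2 equiv), THF, 0 °C; then I2 (1.3 equiv), −78 °C → rt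
Reagents that add atoms: iodine, II
Why: Directed ortho-metalation followed by iodinolysis; the position between the two acetal oxygens is the most acidic and doubly chelated, so the symmetric iodide should form in preference to the isomer next to the methoxy group.

Step 3
Reactants: 4 2-iodo-5-methoxy-1,3-bis(methoxymethoxy)benzene
Product: 5 2-iodo-5-methoxybenzene-1,3-diol
Conditions: HCl (3 M in MeOH), rt
Reagents that add atoms: none
Why: Acid-catalysed acetal exchange with methanol removes both methoxymethyl groups; room temperature and the absence of iodide or reductant should keep the electron-rich C–I bond intact.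

Step 4
Reactants: 5 2-iodo-5-methoxybenzene-1,3-diol
Product: 6 2-iodo-5-methoxy-1,3-phenylene diacetate
Conditions: Ac2O (3 equiv), pyridine, CH2Cl2, 0 °C → rt
Reagents that add atoms: acetic anhydride, CC(=O)OC(C)=O
Why: Base-mediated O-acylation of both phenols; the diacetate is stable on storage, keeps the symmetry of 5 and is the substrate type for which the mild annulation of step 14 is established.

Step 5
Reactants: 7 syringaldehyde (4-hydroxy-3,5-dimethoxybenzaldehyde); 8 4-iodophenylboronic acid
Product: 9 4-(4-iodophenoxy)-3,5-dimethoxybenzaldehyde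
Conditions: Cu(OAc)2 (1.0 equiv), 8 (2 equiv), pyridine (5 equiv), 4 Å molecular sieves, CH2Cl2, air, rt
Reagents that add atoms: none
Why: Chan–Lam O-arylation, which tolerates ortho-substituted phenols and leaves an aryl iodide untouched because no low-valent metal is present; air returns the copper to the divalent state, so the salt is not consumed in the balance.

Step 6
Reactants: 9 4-(4-iodophenoxy)-3,5-dimethoxybenzaldehyde
Product: 11 4-(4-iodophenoxy)-3,5-dimethoxyphenol, via aryl formate 10 (not isolated)
Conditions: mCPBA (1.3 equiv), CH2Cl2, 0 °C → rt; aq Na2S2O3/NaHCO3 wash; then K2CO3 (0.3 equiv), MeOH, rt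
Reagents that add atoms: 3-chloroperoxybenzoic acid (mCPBA), OOC(=O)c1cccc(Cl)c1
Why: Baeyer–Villiger (Dakin-type) oxidation in which the electron-rich trioxygenated aryl group migrates, followed by methanolysis of the formate; without strong acid the peracid oxidises an aryl iodide only slowly, and the reductive wash returns any trivalent iodine to the iodide.

Step 7
Reactants: 11 4-(4-iodophenoxy)-3,5-dimethoxyphenol
Product: 12 1-[2-hydroxy-5-(4-iodophenoxy)-4,6-dimethoxyphenyl]ethan-1-one
Conditions: AcOH (solvent), BF3·OEt2 (3 equiv), 85 °C; aq NaOAc work-up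
Reagents that add atoms: acetic acid, CC(=O)O
Why: Friedel–Crafts C-acylation of a phenol (via its acetate and Fries-type migration), as used for 3,4,5-trioxygenated phenols; the two free ortho positions are equivalent and the iodophenyl ring is much less activated.

Step 8
Reactants: 12 1-[2-hydroxy-5-(4-iodophenoxy)-4,6-dimethoxyphenyl]ethan-1-one
Product: 14 6-(4-iodophenoxy)-5,7-dimethoxy-4H-chromen-4-one, via dimethylamino enaminone 13 (not isolated)
Conditions: Me2NCH(OMe)2 (3 equiv), toluene, 100 °C; evaporate; then conc. HCl, CH2Cl2, rt
Reagents that add atoms: N,N-dimethylformamide dimethyl acetal, COC(OC)N(C)C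
Why: Enaminone condensation of the methyl ketone followed by acid-mediated addition–elimination of the phenol, the standard chromone synthesis from 2-hydroxyacetophenones; it supplies C-2 with no substituent.

Step 9
Reactants: 14 6-(4-iodophenoxy)-5,7-dimethoxy-4H-chromen-4-one; 15 4-(benzyloxy)phenylboronic acid
Product: 16 (2S)-2-[4-(benzyloxy)phenyl]-6-(4-iodophenoxy)-5,7-dimethoxy-2,3-dihydro-4H-chromen-4-one
Conditions: [Rh(OH)(cod)]2 (2.5 mol%), (S)-MeO-F12-BIPHEP [(S)-2,2'-bis[bis(3,4,5-trifluorophenyl)phosphino]-6,6'-dimethoxy-1,1'-biphenyl] (5.5 mol%), 15 (2.5 equiv), CH2Cl2/H2O (10:1), 30 °C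
Reagents that add atoms: none
Why: Hayashi–Miyaura asymmetric 1,4-addition to a chromone: an arylrhodium species (monovalent rhodium) inserts the C-2=C-3 bond and water protonates the enolate. The electron-poor bisphosphine makes the addition fast without added base, so the flavanone should not ring-open, and its axial chirality should direct the aryl group to the Re face of C-2 to set the 2S centre. The aryl iodide is expected to survive because the monovalent rhodium–phosphine complex does not insert into it at this temperature.

Step 10
Reactants: 16 (2S)-2-[4-(benzyloxy)phenyl]-6-(4-iodophenoxy)-5,7-dimethoxy-2,3-dihydro-4H-chromen-4-one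
Product: 17 (2S)-5-hydroxy-2-(4-hydroxyphenyl)-6-(4-iodophenoxy)-7-methoxy-2,3-dihydro-4H-chromen-4-one
Conditions: BCl3 (4 equiv), pentamethylbenzene (3 equiv), CH2Cl2, −78 → 0 °C; MeOH, aq NaHCO3
Reagents that add atoms: none
Why: Chelation-controlled Lewis-acid ether cleavage: boron bound to the C-4 carbonyl delivers chloride to the peri 5-O-methyl group, while the 7-methyl ether has no such neighbour and stays. The benzyl ether is cleaved at low temperature and pentamethylbenzene traps the benzyl cation before it can alkylate the electron-rich rings.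

Step 11
Reactants: 17 (2S)-5-hydroxy-2-(4-hydroxyphenyl)-6-(4-iodophenoxy)-7-methoxy-2,3-dihydro-4H-chromen-4-one
Product: 18 (2S)-5-hydroxy-6-(4-iodophenoxy)-7-methoxy-2-{4-[(triisopropylsilyl)oxy]phenyl}-2,3-dihydro-4H-chromen-4-one
Conditions: TIPSCl (1.15 equiv), imidazole (2.5 equiv), DMF, 0 °C → rt
Reagents that add atoms: triisopropylsilyl chloride (TIPSCl), CC(C)[Si](Cl)(C(C)C)C(C)C
Why: Selective O-silylation: the 5-hydroxyl is locked in a hydrogen bond to the carbonyl and does not react under imidazole conditions; the bulky silyl ether is chosen to withstand the amines of steps 12 and 14.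

Step 12
Reactants: 18 (2S)-5-hydroxy-6-(4-iodophenoxy)-7-methoxy-2-{4-[(triisopropylsilyl)oxy]phenyl}-2,3-dihydro-4H-chromen-4-one; 19 ethynyltrimethylsilane
Product: 20 (2S)-5-hydroxy-7-methoxy-2-{4-[(triisopropylsilyl)oxy]phenyl}-6-{4-[(trimethylsilyl)ethynyl]phenoxy}-2,3-dihydro-4H-chromen-4-one
Conditions: PdCl2(PPh3)2 (3 mol%), CuI (6 mol%), 19 (1.5 equiv), Et3N (3 equiv), THF, rt
Reagents that add atoms: none
Why: Sonogashira coupling of an aryl iodide at room temperature; the C-silyl group prevents double coupling, and the hindered tertiary amine with a blocked 4'-oxygen should leave C-2 alone.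

Step 13
Reactants: 20 (2S)-5-hydroxy-7-methoxy-2-{4-[(triisopropylsilyl)oxy]phenyl}-6-{4-[(trimethylsilyl)ethynyl]phenoxy}-2,3-dihydro-4H-chromen-4-one
Product: 21 (2S)-6-(4-ethynylphenoxy)-5-hydroxy-7-methoxy-2-{4-[(triisopropylsilyl)oxy]phenyl}-2,3-dihydro-4H-chromen-4-one
Conditions: AgNO3 (0.2 equiv), acetone/H2O (5:1), rt, dark
Reagents that add atoms: none
Why: Silver-catalysed protodesilylation of a trimethylsilylalkyne via the silver acetylide, a neutral method that is selective for the C–Si bond over silyl ethers; it avoids the carbonate or fluoride that would endanger the flavanone or the aryl silyl ether.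

Step 14
Reactants: 6 2-iodo-5-methoxy-1,3-phenylene diacetate; 21 (2S)-6-(4-ethynylphenoxy)-5-hydroxy-7-methoxy-2-{4-[(triisopropylsilyl)oxy]phenyl}-2,3-dihydro-4H-chromen-4-one; 22 carbon monoxide
Product: 25 (2S)-5-hydroxy-6-[4-(5-hydroxy-7-methoxy-4-oxo-4H-chromen-2-yl)phenoxy]-7-methoxy-2-{4-[(triisopropylsilyl)oxy]phenyl}-2,3-dihydro-4H-chromen-4-one, via acetylated ynone 23 (not isolated), via diethylamino enaminone 24 (not isolated)
Conditions: PdCl2(PPh3)2 (5 mol%), thiourea (5 mol%), 1,3-bis(diphenylphosphino)propane (5 mol%), 6 (1.2 equiv), CO (1 atm), Et2NH (10 equiv), DMF, 40 °C; then AcOH to pH 6, 40 °C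
Reagents that add atoms: none
Why: PdCl2(PPh3)2 is reduced in the flask to zerovalent palladium, which inserts into the C–I bond of 6; insertion of CO gives an aroyl-palladium species, and the alkyne 21, deprotonated by Et2NH at the metal, is joined by reductive elimination to give ynone 23 (C-4a–C-4 and C-4–C-3). Et2NH then removes both acetates by aminolysis and adds to the ynone to give enaminone 24. A phenol oxygen attacks the amine-bearing carbon and Et2NH is expelled, a 6-endo-trig addition–elimination that forms O-1–C-2 and closes the pyranone; the final mild acidification completes this loss of amine. The closest known reaction type is the palladium-catalysed carbonylative annulation of 2-iodophenols and their acetates with terminal arylacetylenes in diethylamine, which gives flavones. The selectivity needed is 6-endo closure rather than 5-exo closure to an aurone: the acetates keep the phenoxide masked until the carbon–carbon bonds exist, and in 24 the only electrophilic carbon is the one that leads to the six-membered ring. No regiochemical choice arises because 6 is symmetric, so either oxygen gives the same 5-hydroxy-7-methoxy pattern and the other ends as the chelated 5-OH. No stereocentre is formed; C-2 of the flavanone is protected by the low temperature, the absence of oxidant and strong base, and the silyl ether that prevents a 4'-phenoxide.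

Step 15
Reactants: 25 (2S)-5-hydroxy-6-[4-(5-hydroxy-7-methoxy-4-oxo-4H-chromen-2-yl)phenoxy]-7-methoxy-2-{4-[(triisopropylsilyl)oxy]phenyl}-2,3-dihydro-4H-chromen-4-one
Product: 26 (2S)-5-hydroxy-6-[4-(5-hydroxy-7-methoxy-4-oxo-4H-chromen-2-yl)phenoxy]-2-(4-hydroxyphenyl)-7-methoxy-2,3-dihydro-4H-chromen-4-one
Conditions: TBAF (1.2 equiv), AcOH (1.5 equiv), THF, 0 °C
Reagents that add atoms: none
Why: Fluoride-induced cleavage of an aryl silyl ether; buffering with acetic acid keeps the medium near neutral so that the liberated 4'-phenol is not left as a phenoxide next to the epimerisable C-2.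

## Compound list

1 | 5-methoxybenzene-1,3-diol (5-methoxyresorcinol) | COc1cc(O)cc(O)c1 | starting material
2 | 1-methoxy-3,5-bis(methoxymethoxy)benzene | COCOc1cc(OC)cc(OCOC)c1 | intermediate
3 | [4-methoxy-2,6-bis(methoxymethoxy)phenyl]lithium | [Li]c1c(OCOC)cc(OC)cc1OCOC | intermediate (not isolated)
4 | 2-iodo-5-methoxy-1,3-bis(methoxymethoxy)benzene | COCOc1cc(OC)cc(OCOC)c1I | intermediate
5 | 2-iodo-5-methoxybenzene-1,3-diol | COc1cc(O)c(I)c(O)c1 | intermediate
6 | 2-iodo-5-methoxy-1,3-phenylene diacetate | COc1cc(OC(C)=O)c(I)c(OC(C)=O)c1 | intermediate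
7 | syringaldehyde (4-hydroxy-3,5-dimethoxybenzaldehyde) | COc1cc(C=O)cc(OC)c1O | starting material
8 | 4-iodophenylboronic acid | OB(O)c1ccc(I)cc1 | starting material
9 | 4-(4-iodophenoxy)-3,5-dimethoxybenzaldehyde | COc1cc(C=O)cc(OC)c1Oc1ccc(I)cc1 | intermediate
10 | 4-(4-iodophenoxy)-3,5-dimethoxyphenyl formate | COc1cc(OC=O)cc(OC)c1Oc1ccc(I)cc1 | intermediate (not isolated)
11 | 4-(4-iodophenoxy)-3,5-dimethoxyphenol | COc1cc(O)cc(OC)c1Oc1ccc(I)cc1 | intermediate
12 | 1-[2-hydroxy-5-(4-iodophenoxy)-4,6-dimethoxyphenyl]ethan-1-one | CC(=O)c1c(O)cc(OC)c(Oc2ccc(I)cc2)c1OC | intermediate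
13 | (E)-3-(dimethylamino)-1-[2-hydroxy-5-(4-iodophenoxy)-4,6-dimethoxyphenyl]prop-2-en-1-one | CN(C)/C=C/C(=O)c1c(O)cc(OC)c(Oc2ccc(I)cc2)c1OC | intermediate (not isolated)
14 | 6-(4-iodophenoxy)-5,7-dimethoxy-4H-chromen-4-one | COc1cc2occc(=O)c2c(OC)c1Oc1ccc(I)cc1 | intermediate
15 | 4-(benzyloxy)phenylboronic acid | OB(O)c1ccc(OCc2ccccc2)cc1 | starting material
16 | (2S)-2-[4-(benzyloxy)phenyl]-6-(4-iodophenoxy)-5,7-dimethoxy-2,3-dihydro-4H-chromen-4-one | COc1cc2c(c(OC)c1Oc1ccc(I)cc1)C(=O)C[C@@H](c1ccc(OCc3ccccc3)cc1)O2 | intermediate
17 | (2S)-5-hydroxy-2-(4-hydroxyphenyl)-6-(4-iodophenoxy)-7-methoxy-2,3-dihydro-4H-chromen-4-one | COc1cc2c(c(O)c1Oc1ccc(I)cc1)C(=O)C[C@@H](c1ccc(O)cc1)O2 | intermediate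
18 | (2S)-5-hydroxy-6-(4-iodophenoxy)-7-methoxy-2-{4-[(triisopropylsilyl)oxy]phenyl}-2,3-dihydro-4H-chromen-4-one | COc1cc2c(c(O)c1Oc1ccc(I)cc1)C(=O)C[C@@H](c1ccc(O[Si](C(C)C)(C(C)C)C(C)C)cc1)O2 | intermediate
19 | ethynyltrimethylsilane | C#C[Si](C)(C)C | starting material
20 | (2S)-5-hydroxy-7-methoxy-2-{4-[(triisopropylsilyl)oxy]phenyl}-6-{4-[(trimethylsilyl)ethynyl]phenoxy}-2,3-dihydro-4H-chromen-4-one | COc1cc2c(c(O)c1Oc1ccc(C#C[Si](C)(C)C)cc1)C(=O)C[C@@H](c1ccc(O[Si](C(C)C)(C(C)C)C(C)C)cc1)O2 | intermediate
21 | (2S)-6-(4-ethynylphenoxy)-5-hydroxy-7-methoxy-2-{4-[(triisopropylsilyl)oxy]phenyl}-2,3-dihydro-4H-chromen-4-one | C#Cc1ccc(Oc2c(OC)cc3c(c2O)C(=O)C[C@@H](c2ccc(O[Si](C(C)C)(C(C)C)C(C)C)cc2)O3)cc1 | intermediate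
22 | carbon monoxide | [C-]#[O+] | starting material
23 | 2-[3-(4-{[(2S)-5-hydroxy-7-methoxy-4-oxo-2-{4-[(triisopropylsilyl)oxy]phenyl}-3,4-dihydro-2H-chromen-6-yl]oxy}phenyl)prop-2-ynoyl]-5-methoxy-1,3-phenylene diacetate | COc1cc(OC(C)=O)c(C(=O)C#Cc2ccc(Oc3c(OC)cc4c(c3O)C(=O)C[C@@H](c3ccc(O[Si](C(C)C)(C(C)C)C(C)C)cc3)O4)cc2)c(OC(C)=O)c1 | intermediate (not isolated)
24 | (2S)-6-{4-[1-(diethylamino)-3-(2,6-dihydroxy-4-methoxyphenyl)-3-oxoprop-1-en-1-yl]phenoxy}-5-hydroxy-7-methoxy-2-{4-[(triisopropylsilyl)oxy]phenyl}-2,3-dihydro-4H-chromen-4-one (alkene geometry not fixed) | COc1cc(O)c(C(=O)C=C(N(CC)CC)c2ccc(Oc3c(OC)cc4c(c3O)C(=O)C[C@@H](c3ccc(O[Si](C(C)C)(C(C)C)C(C)C)cc3)O4)cc2)c(O)c1 | intermediate (not isolated)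
25 | (2S)-5-hydroxy-6-[4-(5-hydroxy-7-methoxy-4-oxo-4H-chromen-2-yl)phenoxy]-7-methoxy-2-{4-[(triisopropylsilyl)oxy]phenyl}-2,3-dihydro-4H-chromen-4-one | COc1cc(O)c2c(=O)cc(-c3ccc(Oc4c(OC)cc5c(c4O)C(=O)C[C@@H](c4ccc(O[Si](C(C)C)(C(C)C)C(C)C)cc4)O5)cc3)oc2c1 | intermediate
26 | (2S)-5-hydroxy-6-[4-(5-hydroxy-7-methoxy-4-oxo-4H-chromen-2-yl)phenoxy]-2-(4-hydroxyphenyl)-7-methoxy-2,3-dihydro-4H-chromen-4-one | COc1cc(O)c2c(=O)cc(-c3ccc(Oc4c(OC)cc5c(c4O)C(=O)C[C@@H](c4ccc(O)cc4)O5)cc3)oc2c1 | target

## Step count and least certain steps

Total: 15 steps. Longest linear sequence: 11 steps (7 → 26, steps 5–15); the iodoresorcinol arm (steps 1–4) joins at step 14.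

**Step 14 (key step).** Three processes may interfere.
- The di-ortho-substituted arylpalladium species may take up CO slowly at one atmosphere, so that it couples with the alkyne directly without the carbonyl carbon.
- The amine may capture the aroyl-palladium species (aminocarbonylation).
- Long exposure to Et2NH may open and re-close ring C of the flavanone, eroding enantiopurity.

The fallback makes the same ynone without CO and shortens the amine contact. It sets out from 2 and 21. Aryllithium 3 (formed as in step 2) is quenched with CO2 to give 4-methoxy-2,6-bis(methoxymethoxy)benzoic acid F1. Under neutral conditions 1-chloro-N,N,2-trimethylprop-1-en-1-amine converts it into 4-methoxy-2,6-bis(methoxymethoxy)benzoyl chloride F2. An acyl Sonogashira coupling of F2 with 21 (PdCl2(PPh3)2, CuI, Et3N, THF, rt) gives the bis(methoxymethyl) ynone F3. HCl in MeOH at rt removes the acetals to give the dihydroxy ynone F4, and brief treatment with Et2NH in THF at rt closes it through enaminone 24. The route is rejoined at 25.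

**Step 9.** The electron-rich, peri-substituted chromone may react slowly, facial selectivity may be insufficient, the product may ring-open and take up a second aryl group, or rhodium may insert into the C–I bond. The fallback sets out from 12. Claisen–Schmidt condensation with 4-(benzyloxy)benzaldehyde (KOH, EtOH) gives the 2'-hydroxychalcone F5, and NaOAc in refluxing EtOH cyclises it to the racemic flavanone F6. A kinetic resolution by asymmetric transfer hydrogenation follows (RuCl(p-cymene)(TsDPEN), using the antipode that consumes the 2R enantiomer, HCO2H/Et3N). It reduces the unwanted enantiomer to the cis-flavan-4-ol F7 and leaves the 2S ketone. The route is rejoined at 16.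

**Step 10.** The Lewis acid may open ring C through the benzylic cation at C-2, which the para-oxygenated aryl group stabilises, with loss of enantiopurity. Discrimination between the 5- and 7-methyl ethers may also fade on warming. The fallback moves the demethylation to the achiral stage and sets out from 14. BCl3 (CH2Cl2, −78 → 0 °C) gives 5-hydroxy-6-(4-iodophenoxy)-7-methoxy-4H-chromen-4-one F8. BnBr and K2CO3 in DMF at 60 °C give the 5-benzyl ether F9. The conjugate addition of step 9 with 15 then gives the dibenzyl flavanone F10. Both benzyl groups are removed with BCl3 and pentamethylbenzene at −78 °C within minutes, far milder than a demethylation. The route is rejoined at 17.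

**Step 5.** Transmetalation and C–O bond formation may be slow at a phenol flanked by two methoxy groups and deactivated by the para-formyl group, while protodeboronation and homocoupling consume 8. The fallback is a metal-free arylation and sets out from 7. The salt (4-iodophenyl)(2,4,6-trimethoxyphenyl)iodonium tosylate F11 is prepared in one pot from 1,4-diiodobenzene, mCPBA and TsOH, then 1,3,5-trimethoxybenzene. With K2CO3 in MeCN at 40 °C it transfers its less electron-rich aryl group to the phenoxide by ligand coupling on trivalent iodine, a reaction that tolerates di-ortho-substituted phenols. The route is rejoined at 9.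

**Step 2.** Lithiation may also occur between an acetal oxygen and the methoxy group, which would lead to the unsymmetrical iodide and in the end to the 7-hydroxy-5-methoxy isomer. The fallback removes the regiochemical question through threefold symmetry; it replaces steps 1–4 and sets out from 21 and commercial phloroglucinol. I2 and NaHCO3 in THF/H2O at 0 °C give 2-iodobenzene-1,3,5-triol F12. Ac2O and pyridine give the triacetate F13. F13, 21 and 22 under the conditions of step 14 give the 5,7-dihydroxyflavone analogue F14. Trimethylsilyldiazomethane in toluene/MeOH at rt methylates only the acidic, non-chelated 7-hydroxyl. The route is rejoined at 25.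

## Further compounds

F1 | step 14 | 4-methoxy-2,6-bis(methoxymethoxy)benzoic acid | COCOc1cc(OC)cc(OCOC)c1C(=O)O
F2 | step 14 | 4-methoxy-2,6-bis(methoxymethoxy)benzoyl chloride | COCOc1cc(OC)cc(OCOC)c1C(=O)Cl
F3 | step 14 | (2S)-5-hydroxy-7-methoxy-6-(4-{3-[4-methoxy-2,6-bis(methoxymethoxy)phenyl]-3-oxoprop-1-yn-1-yl}phenoxy)-2-{4-[(triisopropylsilyl)oxy]phenyl}-2,3-dihydro-4H-chromen-4-one | COCOc1cc(OC)cc(OCOC)c1C(=O)C#Cc1ccc(Oc2c(OC)cc3c(c2O)C(=O)C[C@@H](c2ccc(O[Si](C(C)C)(C(C)C)C(C)C)cc2)O3)cc1
F4 | step 14 | (2S)-6-{4-[3-(2,6-dihydroxy-4-methoxyphenyl)-3-oxoprop-1-yn-1-yl]phenoxy}-5-hydroxy-7-methoxy-2-{4-[(triisopropylsilyl)oxy]phenyl}-2,3-dihydro-4H-chromen-4-one | COc1cc(O)c(C(=O)C#Cc2ccc(Oc3c(OC)cc4c(c3O)C(=O)C[C@@H](c3ccc(O[Si](C(C)C)(C(C)C)C(C)C)cc3)O4)cc2)c(O)c1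
F5 | step 9 | (E)-3-[4-(benzyloxy)phenyl]-1-[2-hydroxy-5-(4-iodophenoxy)-4,6-dimethoxyphenyl]prop-2-en-1-one | COc1cc(O)c(C(=O)/C=C/c2ccc(OCc3ccccc3)cc2)c(OC)c1Oc1ccc(I)cc1
F6 | step 9 | racemic 2-[4-(benzyloxy)phenyl]-6-(4-iodophenoxy)-5,7-dimethoxy-2,3-dihydro-4H-chromen-4-one | COc1cc2c(c(OC)c1Oc1ccc(I)cc1)C(=O)CC(c1ccc(OCc3ccccc3)cc1)O2
F7 | step 9 | (2R,4R)-2-[4-(benzyloxy)phenyl]-6-(4-iodophenoxy)-5,7-dimethoxy-3,4-dihydro-2H-chromen-4-ol | O[C@@H]1C[C@H](c2ccc(OCc3ccccc3)cc2)Oc2cc(OC)c(Oc3ccc(I)cc3)c(OC)c21
F8 | step 10 | 5-hydroxy-6-(4-iodophenoxy)-7-methoxy-4H-chromen-4-one | COc1cc2occc(=O)c2c(O)c1Oc1ccc(I)cc1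
F9 | step 10 | 5-(benzyloxy)-6-(4-iodophenoxy)-7-methoxy-4H-chromen-4-one | COc1cc2occc(=O)c2c(OCc2ccccc2)c1Oc1ccc(I)cc1
F10 | step 10 | (2S)-5-(benzyloxy)-2-[4-(benzyloxy)phenyl]-6-(4-iodophenoxy)-7-methoxy-2,3-dihydro-4H-chromen-4-one | COc1cc2c(c(OCc3ccccc3)c1Oc1ccc(I)cc1)C(=O)C[C@@H](c1ccc(OCc3ccccc3)cc1)O2
F11 | step 5 | (4-iodophenyl)(2,4,6-trimethoxyphenyl)iodonium 4-methylbenzenesulfonate | COc1cc(OC)c([I+]c2ccc(I)cc2)c(OC)c1.Cc1ccc(cc1)S(=O)(=O)[O-]
F12 | step 2 | 2-iodobenzene-1,3,5-triol | Oc1cc(O)c(I)c(O)c1
F13 | step 2 | 2-iodobenzene-1,3,5-triyl triacetate | CC(=O)Oc1cc(OC(C)=O)c(I)c(OC(C)=O)c1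
F14 | step 2 | (2S)-6-[4-(5,7-dihydroxy-4-oxo-4H-chromen-2-yl)phenoxy]-5-hydroxy-7-methoxy-2-{4-[(triisopropylsilyl)oxy]phenyl}-2,3-dihydro-4H-chromen-4-one | Oc1cc(O)c2c(=O)cc(-c3ccc(Oc4c(OC)cc5c(c4O)C(=O)C[C@@H](c4ccc(O[Si](C(C)C)(C(C)C)C(C)C)cc4)O5)cc3)oc2c1
A1 | alternative 1 | 2-[4-(ethynyloxy)-3,5-dimethoxyphenyl]-1,3-dioxolane | C#COc1c(OC)cc(cc1OC)C1OCCO1
A2 | alternative 1 | methyl coumalate (methyl 2-oxo-2H-pyran-5-carboxylate) | COC(=O)c1ccc(=O)oc1
A3 | alternative 1 | methyl 4-[4-(1,3-dioxolan-2-yl)-2,6-dimethoxyphenoxy]benzoate | COC(=O)c1ccc(Oc2c(OC)cc(cc2OC)C2OCCO2)cc1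
A4 | alternative 2 | 4-[4-(5,7-dimethoxy-4-oxo-4H-chromen-2-yl)phenoxy]-3-methoxycyclobut-2-en-1-one | COC1=CC(=O)C1Oc1ccc(cc1)-c1cc(=O)c2c(OC)cc(OC)cc2o1
A5 | alternative 2 | (R)-({5-[4-(benzyloxy)phenyl]-5-[(tert-butyldimethylsilyl)oxy]pent-1-yn-1-yl}oxy)triisopropylsilane | CC(C)[Si](OC#CCC[C@@H](O[Si](C)(C)C(C)(C)C)c1ccc(OCc2ccccc2)cc1)(C(C)C)C(C)C
A6 | alternative 2 | 2-{(3R)-3-[4-(benzyloxy)phenyl]-3-[(tert-butyldimethylsilyl)oxy]propyl}-6-[4-(5,7-dimethoxy-4-oxo-4H-chromen-2-yl)phenoxy]-5-methoxy-3-[(triisopropylsilyl)oxy]phenol | Oc1c(CC[C@@H](O[Si](C)(C)C(C)(C)C)c2ccc(OCc3ccccc3)cc2)c(O[Si](C(C)C)(C(C)C)C(C)C)cc(OC)c1Oc1ccc(cc1)-c1cc(=O)c2c(OC)cc(OC)cc2o1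
A7 | alternative 3 | 3-[4-(5,7-dimethoxy-4-oxo-4H-chromen-2-yl)phenoxy]-6-hydroxy-2,4-dimethoxybenzaldehyde | O=Cc1c(O)cc(OC)c(Oc2ccc(cc2)-c2cc(=O)c3c(OC)cc(OC)cc3o2)c1OC
A8 | alternative 3 | 1-(benzyloxy)-4-ethenylbenzene (4-(benzyloxy)styrene) | C=Cc1ccc(OCc2ccccc2)cc1
A9 | alternative 3 | 2-(4-{[(2S,4S)-2-[4-(benzyloxy)phenyl]-4,5,7-trimethoxy-3,4-dihydro-2H-chromen-6-yl]oxy}phenyl)-5,7-dimethoxy-4H-chromen-4-one | CO[C@H]1C[C@@H](c2ccc(OCc3ccccc3)cc2)Oc2cc(OC)c(Oc3ccc(cc3)-c3cc(=O)c4c(OC)cc(OC)cc4o3)c(OC)c21
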